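## Structural features

The target is a germacranolide: a ten-membered carbocycle (C1–C10) with an E-trisubstituted C4=C5 alkene and a Z-trisubstituted C1=C10 alkene, fused at C6–C7 to an α-methylene-γ-butyrolactone (O6–C12(=O)–C11(=C13)–C7). Four contiguous oxygenated stereocentres run from C6 to C9. The lactone is cis-fused (O6 and C11 on the same ring face), the tertiary C7 hydroxyl and the C8 angelate lie together on the opposite face, and the C9 hydroxyl is threo to C8 along the chain; C6 and C9 are both allylic. Fragile elements are the methylene lactone (Michael acceptor), the angelate (Z to E isomerisation, acyl migration), the β-hydroxy lactone motif at C7 (elimination, and translactonisation to O8 whenever O8 is free) and the 1,5-diene in a medium ring (acid-induced transannular cyclisation). The real difficulty is closing a strained ten-membered ring that holds one E and one Z trisubstituted alkene next to a fully substituted, oxygen-bearing C7. The key step exploits the C1=C10 alkene: C1 and C10 are first joined through sulfur in an eleven-membered ring, which closes by simple S-alkylation, and the sulfur is then excised as SO2. Because C10 ends up trigonal, the sulfur-bearing carbon needs no stereocontrol, and all four oxygenated stereocentres can be set beforehand in open-chain chemistry.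

## Logic of the disconnections

37 ⇐ 36 ⇐ 33 (O9–benzyl bond, C8–O acyl bond). The Z ester of 34 isomerises with base or nucleophiles and a free O9 beside it invites acyl migration, so these bonds are made last. Cutting them reduces 37 to 33, in which only O9 is masked. The forward acylation must pick the secondary O8 over the tertiary O7 without isomerising the ester, and the final unmasking must be neutral.

33 ⇐ 30 (C11=C13). The exocyclic methylene is the most electrophilic site, and C13 is not part of the skeleton that leaves the key step. Removing it gives a saturated lactone. The forward step must enolise C11 without expelling the β-oxygen at C7, so O7 (and O8) are used as alkoxides.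

30 ⇐ 29 ⇐ 27 ⇐ 26 (O6–C12 acyl bond, C12 oxidation level, O7/O8 ketal, two O–Si bonds). An enolisable lactone with a β-oxygen cannot pass through hydroxide chemistry, so the lactone is opened and C12 lowered to a silyl-protected alcohol. O7 and O8 are tied as an acetonide so that only O6 can capture C12 (O8 is also γ to C12). O6 and O12 both carry fluoride-labile groups, so one deprotection frees exactly the pair that lactonises. The acetonide hydrolysis must be mild enough for the 1,5-diene.

26 ⇐ 23 (C1=C10, key disconnection). The Z alkene is traced back to a C1–SO2–C10 bridge in an eleven-membered ring. This turns a medium-ring C–C closure into a contraction and makes C10 stereochemically irrelevant. In 23 every hydroxyl is capped (difluorocarbene would otherwise insert into O–H), O9 is an ether (poor leaving group β to the sulfone), and nothing else is base-sensitive. The forward step must give Z geometry and must contract faster than the C10 carbanion eliminates O9.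

23 ⇐ 21 ⇐ 20 ⇐ 18 (S oxidation level, O9–benzyl, S–C1). The thiacycle is opened at the S–C1 bond, giving a C10 thiolate and a primary C1 chloride. This is the most favourable way to close a large ring at sulfur. It needs high dilution and a sulfide-to-sulfone oxidation that spares the C4=C5 alkene.

18 ⇐ 17 (S–C10). Sulfur is removed from C10 to leave a C9–C10 trans-epoxide. The epoxide carries the C9 configuration, and whichever C10 configuration results is acceptable. The opening must be regioselective for C10, anti, and must not touch C1–Cl.

17 ⇐ 16 ⇐ 15 ⇐ 10 + 13 (O6–Si, C6–H, C5–C6). The C5–C6 bond is the convergent cut, separating the C1–C5 arm 13 from the oxygenated core 10. C6 is taken to the ketone level so that its configuration is set by reduction. The reduction must be Felkin-selective, and the epoxide and chloride must survive the organolithium.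

13 ⇐ 11 (C4–C15, C5–I). Methyl and iodine are removed from the E alkene to give a terminal alkyne. The forward carbometalation must be syn and regioselective.

10 ⇐ 9 ⇐ 8 ⇐ 7 (both epoxide C–O bonds, ketal, C6–N). The epoxide goes back to the E alkene, which needs reagent-controlled facial selectivity. The acetonide and the amide go back to an acylal that holds O7 and C6 together.

7 ⇐ 4 + 5 (C7–C8). The aldol bond is cut beside the quaternary carbinol. C7 then comes from the chiral pool by self-regeneration of the stereocentre, and 5 supplies C8–C10 and C14 with the E alkene in place. The forward step needs attack anti to the acetal tert-butyl group and anti aldol topicity at C8.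

4 ⇐ 3 ⇐ 2 ⇐ 1 (O12–Si, C12 oxidation level, acetal). The side-chain carboxyl of 1 is lowered before the aldol so that C6 and C12 are differentiated from the outset and no lactone can form between O8 and C12.

## Other disconnections considered

Alternative 1: The cut removes C12 as carbon monoxide by breaking C11–C12 and C12–O6, leaving the ten-membered ethynyl diol A1 with the angelate and a C9 silyl ether already in place. The forward step is a cyclocarbonylation with PdCl2(PPh3)2 and SnCl2 under CO: palladium adds across the alkyne, CO inserts, and O6 captures the acyl group to give A2, one desilylation from the target. In its favour, lactone and methylene arrive together, late and without base, so there is no lactone enolate, no β-oxygen elimination and no separate C13 installation. On the lactone end-game it is the better plan. Against it, it does nothing for the ten-membered ring or the Z alkene, which another ring closure must still deliver. The tertiary propargylic O7 can compete with O6 (β-lactone pathway), and palladium hydride chemistry must coexist with a 1,5-diene, an allylic alcohol and the angelate. Structurally the two plans are complementary. Mechanistically this one trades carbanion chemistry for carbonylation. Its overall step economy cannot be judged, because the hard part lies outside its key step.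

Alternative 2: The cut is C7–C8. An open chain A3 carries a C8 aldehyde at one end and a 3-(bromomethyl)-4-alkoxybutenolide at the other. Indium or CrCl2 would turn the bromide into an allylmetal that attacks the aldehyde through C7, closing the ring, creating C7 and C8 and unveiling the methylene in A4. In its favour are convergence and a key step that builds ring, lactone, methylene and two stereocentres at once. In step economy it is the better plan, and in functional-group tolerance at least its equal. Against it, the nucleophilic carbon is an oxygen-bearing vinylogous carbonate position that must become a quaternary centre, and the ring is closed end to end against medium-ring strain. The facial outcome at C7 and C8 rests only on C6 and C9 in a macrocyclic transition state. The chosen plan sets all four stereocentres in open-chain reactions with established models and forms the carbocycle by a contraction driven by SO2 loss; it is longer but more predictable.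

Alternative 3: The retron reconnects C4–C9, so that the ten-membered ring is hidden in the trans-decalin A5 with a C9 tertiary alkoxide and an equatorial C5 mesylate. The forward step is a Grob fragmentation with KOtBu to the dienone A6. In its favour, the fragmentation is stereospecific, so the 4E geometry follows from the decalin configuration, and the Z alkene pre-exists in a cyclohexene. For alkene geometry it is the better plan, and for medium-ring strain the equal of a contraction. C13 is also present early, which shortens the end-game. Against it, A5 needs six contiguous stereocentres on a decalin, including quaternary C4 and tertiary C9. C9 is then destroyed and must be re-set by reducing a ketone on a flexible ring. That ketone is flanked by C8–H, so alkoxide base can epimerise C8 or expel O7. The chosen plan keeps C9 as an ether throughout and is likely shorter.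

Key step: step 16

Remark: locants C1–C15 are those of the germacrane skeleton, and R/S labels in descriptive names refer to these positions.
Remark: anti (SN2) opening of the trans-epoxide can only give the 9,10-anti sulfide, so 23 is the 10R sulfone; a 10S drawing of this sulfone would not follow from this sequence, and the epimer is immaterial because C10 becomes trigonal.
Remark: the L-sorbose-derived enantiomer of the fructose-based epoxidation ketone is assumed to be in hand as a catalyst.

Step 1
Reactants: 1 (R)-malic acid
Product: 2 cis-dioxolanone acid 2-[(2R,4R)-2-tert-butyl-5-oxo-1,3-dioxolan-4-yl]acetic acid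
Conditions: tBuCHO, TsOH·H2O (cat.), H2SO4 (cat.), pentane, reflux (Dean–Stark); recrystallisation
Reagents that add atoms: pivalaldehyde, CC(C)(C)C=O
Why: Acid-catalysed acetalisation of the α-hydroxy acid unit under thermodynamic control; the cis isomer (tert-butyl and CH2CO2H on the same face) is favoured and crystallises. C7 is untouched and the new acetal centre is the relay for self-regeneration of the stereocentre.

Step 2
Reactants: 2 cis-dioxolanone acid
Product: 3 (2R,5R)-2-tert-butyl-5-(2-hydroxyethyl)-1,3-dioxolan-4-one
Conditions: BH3·SMe2, THF, 0 °C → rt; aqueous work-up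
Reagents that add atoms: none
Why: Borane reduces a free carboxylic acid through its acyloxyborane much faster than the lactone-type carbonyl of the dioxolanone. The product is silylated without delay because the hydroxyethyl arm can translactonise.

Step 3
Reactants: 3 hydroxyethyl dioxolanone
Product: 4 (2R,5R)-2-tert-butyl-5-[2-(tert-butyldiphenylsilyloxy)ethyl]-1,3-dioxolan-4-one
Conditions: tBuPh2SiCl, imidazole, DMF, 0 °C → rt
Reagents that add atoms: tert-butyldiphenylsilyl chloride, CC(C)(C)[Si](Cl)(c1ccccc1)c1ccccc1
Why: Standard silylation of a primary alcohol. TBDPS is chosen because it must survive acid (step 6), organolithium, hydride and hydroxide before fluoride removes it.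

Step 4
Reactants: 4 silyloxyethyl dioxolanone; 5 (E)-crotonaldehyde
Product: 7 aldol adduct (2R,5S)-2-tert-butyl-5-[2-(tert-butyldiphenylsilyloxy)ethyl]-5-[(1S,2E)-1-hydroxybut-2-enyl]-1,3-dioxolan-4-one, via lithium enolate 6 (not isolated)
Conditions: LiN(iPr)2, THF, −78 °C; then 5, −78 °C; AcOH quench at −78 °C
Reagents that add atoms: none
Why: Aldol addition of a dioxolanone enolate (self-regeneration of stereocentres): the aldehyde enters anti to the tert-butyl group, so C7 keeps the configuration of 1. A Zimmerman–Traxler chair with the propenyl group equatorial and the CH2CH2OSi arm cis to O–Li should place O8 anti to O7 (8S). The lithium enolate adds 1,2 to the enal at −78 °C.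

Step 5
Reactants: 7 aldol adduct
Product: 8 Weinreb amide diol (2S,3S,4E)-2-[2-(tert-butyldiphenylsilyloxy)ethyl]-2,3-dihydroxy-N-methoxy-N-methylhex-4-enamide
Conditions: MeNH(OMe)·HCl, AlMe3, CH2Cl2, 0 °C → rt; aqueous Rochelle salt
Reagents that add atoms: N,O-dimethylhydroxylamine hydrochloride, CNOC.Cl
Why: Aminolysis of a lactone-type carbonyl by the aluminium amide of N,O-dimethylhydroxylamine (Weinreb amide formation). The unmasked hemiacetal loses pivalaldehyde on work-up and frees O7, while O8 is held as an aluminium alkoxide, which disfavours retro-aldol cleavage.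

Step 6
Reactants: 8 Weinreb amide diol
Product: 9 acetonide (4S,5S)-4-[2-(tert-butyldiphenylsilyloxy)ethyl]-N-methoxy-N,2,2-trimethyl-5-[(E)-prop-1-enyl]-1,3-dioxolane-4-carboxamide
Conditions: Me2C(OMe)2, camphorsulfonic acid (cat.), acetone, rt
Reagents that add atoms: 2,2-dimethoxypropane, COC(C)(C)OC
Why: Acid-catalysed transketalisation; the tertiary C7 and secondary C8 hydroxyls are the only diol present and close the five-membered acetonide.

Step 7
Reactants: 9 acetonide
Product: 10 epoxy Weinreb amide (7S,8S,9R,10S; trans-epoxide at C9–C10)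
Conditions: 1,2:4,5-di-O-isopropylidene-β-L-erythro-2,3-hexodiulo-2,6-pyranose (enantiomer of the Shi ketone, cat.), KHSO5 (Oxone), K2CO3, Bu4NHSO4, MeCN/CH2(OMe)2/aq. Na2B4O7 buffer, 0 °C
Reagents that add atoms: potassium peroxymonosulfate (Oxone), [K+].[O-]S(=O)(=O)OO
Why: Shi epoxidation (chiral dioxirane, spiro transition state) is reagent-controlled for trans-disubstituted alkenes. The L-series ketone is needed because the required face at C9 (oxygen threo to O8) is opposite to the one the fructose-derived ketone attacks. C10 is set as well but is lost later.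

Step 8
Reactants: 11 5-chloropent-1-yne
Product: 13 (E)-5-chloro-1-iodo-2-methylpent-1-ene, via alkenylalane 12 (not isolated)
Conditions: AlMe3, Cp2ZrCl2 (cat.), CH2Cl2, 0 °C → rt; then I2, THF, −30 °C
Reagents that add atoms: trimethylaluminium, C[Al](C)C; iodine, II
Why: Zirconium-catalysed carboalumination of a terminal alkyne (Negishi) adds methyl and aluminium syn, with aluminium at the terminus. Iodinolysis with retention gives the E iodide, which fixes the C4=C5 geometry and brings in C15; the alkyl chloride is inert.

Step 9
Reactants: 10 epoxy Weinreb amide; 13 alkenyl iodide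
Product: 15 enone (C6 ketone; 7S,8S,9R,10S; 4E), via alkenyllithium 14 (not isolated)
Conditions: 13, tBuLi, Et2O, −78 °C; then 10, THF, −78 → −40 °C; aq. NH4Cl
Reagents that add atoms: none
Why: Iodine–lithium exchange retains alkene geometry. The alkenyllithium acylates the Weinreb amide through a chelated tetrahedral intermediate that collapses only on work-up, so no over-addition occurs. Epoxide and primary chloride do not react with an organolithium at −78 °C.

Step 10
Reactants: 15 enone
Product: 16 allylic alcohol (6S,7R,8S,9R,10S; 4E)
Conditions: Li(sBu)3BH, THF, −78 °C; aq. NH4Cl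
Reagents that add atoms: none
Why: Felkin–Anh 1,2-reduction with a bulky hydride: the C7–O bond stands anti to the incoming hydride and the ring carbon C8, with its cis epoxide arm, takes the inside position. Hydride then passes the smaller CH2CH2OSi arm and should give the 6S alcohol. The β,β-disubstituted enone resists conjugate reduction.

Step 11
Reactants: 16 allylic alcohol
Product: 17 O6 tert-butyldimethylsilyl ether of 16 (6S,7S,8S,9R,10S)
Conditions: tBuMe2SiOTf, 2,6-lutidine, CH2Cl2, −78 °C
Reagents that add atoms: tert-butyldimethylsilyl triflate, CC(C)(C)[Si](C)(C)OS(=O)(=O)C(F)(F)F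
Why: Silylation of a hindered secondary alcohol with the silyl triflate at low temperature. TBS is chosen so that O6 and O12 are later freed together by fluoride.

Step 12
Reactants: 17 silyl ether epoxide
Product: 18 9-hydroxy-10-acetylthio chloride (6S,7S,8S,9S,10R)
Conditions: AcSH (excess), toluene, 40 °C
Reagents that add atoms: thioacetic acid, CC(=O)S
Why: Anti ring opening of the epoxide by thioacetic acid should occur at C10, which is less hindered and remote from the electron-withdrawing dioxolane, giving the 9,10-anti product. Without base the primary chloride is untouched. Acetyl migration from S to O9 would be harmless, because both isomers give the same thiolate in step 13.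

Step 13
Reactants: 18 hydroxy thioacetate
Product: 20 eleven-membered cyclic sulfide (S between C1 and C10; 4E; 6-OTBS; 7,8-O-isopropylidene; 9-OH; 12-OTBDPS; 6S,7S,8S,9S,10R), via C10 thiol 19 (not isolated)
Conditions: Cs2CO3, NaI (cat.), MeOH/DMF, degassed, 45 °C, slow addition to 2 mM
Reagents that add atoms: none
Why: Methanolysis frees the C10 thiolate, which displaces the primary C1 chloride (iodide-assisted) in an 11-exo-tet macrocyclic S-alkylation. Slow addition keeps the thiolate dilute and degassing prevents disulfide formation.

Step 14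
Reactants: 20 cyclic sulfide alcohol
Product: 21 O9 4-methoxybenzyl ether of 20
Conditions: NaH, 4-MeOC6H4CH2Cl, Bu4NI (cat.), DMF, 0 °C → rt
Reagents that add atoms: 4-methoxybenzyl chloride, COc1ccc(CCl)cc1
Why: Williamson etherification of the only free hydroxyl. O9 must be an ether because it will sit β to the sulfone in the basic key step and must be removable last under neutral oxidative conditions.

Step 15
Reactants: 21 cyclic sulfide
Product: 23 eleven-membered cyclic sulfone (C1–SO2–C10; 6S,7S,8S,9S,10R), via sulfoxide 22 (not isolated)
Conditions: (NH4)6Mo7O24·4H2O (cat.), 30% H2O2, EtOH, 0 °C → rt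
Reagents that add atoms: hydrogen peroxide, OO
Why: Molybdate-catalysed peroxide oxidation takes sulfides to sulfones through the sulfoxide and, unlike peracids, leaves trisubstituted alkenes alone.

Step 16
Reactants: 23 cyclic sulfone
Product: 26 ten-membered (4E,1(10)Z)-diene (6-OTBS; 7,8-O-isopropylidene; 9-OPMB; 12-OTBDPS; 6S,7S,8S,9R), via α-bromo sulfone 24 (not isolated), via episulfone 25 (not isolated)
Conditions: KOH/Al2O3, CBr2F2, tBuOH/CH2Cl2, 0 °C → rt
Reagents that add atoms: none
Why: Ramberg–Bäcklund reaction with in situ halogenation: KOH on alumina deprotonates the sulfone at the less hindered C1 methylene and CBr2F2 transfers bromine to give 24; deprotonation at C10 then triggers a 1,3-displacement of bromide (3-exo-tet, W-arranged H–C10–S–C1–Br) that closes the thiirane dioxide of 25, and cheletropic loss of SO2 leaves the C1=C10 double bond. The ten-membered carbocycle is not closed end to end but arises by contraction of the eleven-membered ring, so the only ring-forming event is the 3-exo-tet episulfone closure. The closest known reaction type is the Ramberg–Bäcklund ring contraction of medium and large cyclic sulfones to cycloalkenes. No stereocentre is created; C10 loses its configuration, which is why the 10R epimer from the anti epoxide opening serves as well as any. The step needs Z geometry at C1=C10 and contraction in preference to β-elimination of the C9 oxygen. The cis-fused episulfone, and the cis-cycloalkene that follows, should be the less strained in a ring that already holds an E alkene, and the weak heterogeneous base should not equilibrate it. O9 is an ether and therefore a poor leaving group, every hydroxyl is capped so difluorocarbene has no O–H to insert into, and silyl ethers, acetonide and PMB ether are inert to KOH.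

Step 17
Reactants: 26 ten-membered diene
Product: 27 C6,C12-diol (7,8-O-isopropylidene; 9-OPMB; 6S,7R,8S,9R)
Conditions: Bu4NF, THF, 0 → 40 °C
Reagents that add atoms: none
Why: Fluoride cleaves both silyl ethers and leaves acetonide and PMB ether untouched, so the two hydroxyls that must lactonise are released in one operation.

Step 18
Reactants: 27 diol
Product: 29 cis-fused 6,12-lactone (7,8-O-isopropylidene; 9-OPMB; 6S,7R,8S,9R), via lactol 28 (not isolated)
Conditions: 2,2,6,6-tetramethylpiperidine-1-oxyl (TEMPO, cat.), PhI(OAc)2, CH2Cl2, rt
Reagents that add atoms: none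
Why: Oxoammonium oxidation converts the primary alcohol into the aldehyde, which the C6 hydroxyl traps as the lactol; further oxidation gives the lactone (oxidative lactonisation of a 1,4-diol). O8 is locked in the acetonide, so only the 6,12-olide can form.

Step 19
Reactants: 29 lactone acetonide
Product: 30 7,8-dihydroxy lactone (9-OPMB; 6S,7S,8S,9R)
Conditions: AcOH/H2O/THF (3:1:1), 45 °C
Reagents that add atoms: none
Why: Hydrolysis of the isopropylidene acetal with a weak aqueous acid, chosen to spare the PMB ether and to avoid protonating the 1,5-diene.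

Step 20
Reactants: 30 dihydroxy lactone
Product: 33 α-methylene lactone diol (9-OPMB; 6S,7S,8S,9R), via Mannich base 31 (not isolated), via trimethylammonium iodide 32 (not isolated)
Conditions: LiN(SiMe3)2 (3.3 equiv), THF, −78 °C; Me2N=CH2 I (Eschenmoser's salt), −78 → 0 °C; aq. NH4Cl; then MeI, MeOH, rt; NaHCO3, CH2Cl2/H2O
Reagents that add atoms: Eschenmoser's salt (N,N-dimethylmethyleneiminium iodide), C=[N+](C)C.[I-]
Why: Mannich methylenation of a lactone: excess amide base forms the C7,C8-dialkoxide and the C11 enolate, an oxido-enolate that cannot expel the C7 oxygen. Aminomethylation, N-methylation and E1cB loss of trimethylamine then give the exocyclic alkene; no stereocentre remains at C11.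

Step 21
Reactants: 33 methylene lactone diol; 34 angelic acid
Product: 36 C8 angelate (9-OPMB; 6S,7R,8S,9R), via mixed anhydride 35 (not isolated)
Conditions: 34, 2,4,6-Cl3C6H2COCl, Et3N, toluene, rt; then 33, 80 °C
Reagents that add atoms: none
Why: Yamaguchi-type esterification through the mixed anhydride, run without nucleophilic catalyst because such catalysts isomerise angelates to tiglates. The secondary C8 hydroxyl is acylated, the tertiary C7 hydroxyl is not, and O9 is still blocked.

Step 22
Reactants: 36 angelate PMB ether
Product: 37 target CNP0292337.1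
Conditions: DDQ, CH2Cl2/pH 7 buffer, 0 °C
Reagents that add atoms: none
Why: Oxidative cleavage of the PMB ether by DDQ (hydride abstraction, then hydrolysis of the oxocarbenium ion) under buffered conditions should not touch the alkenes, the methylene lactone or the angelate.

## Compound list

1 | (R)-malic acid | OC(=O)C[C@@H](O)C(O)=O | starting material
2 | 2-[(2R,4R)-2-tert-butyl-5-oxo-1,3-dioxolan-4-yl]acetic acid | CC(C)(C)[C@@H]1O[C@H](CC(O)=O)C(=O)O1 | intermediate
3 | (2R,5R)-2-tert-butyl-5-(2-hydroxyethyl)-1,3-dioxolan-4-one | CC(C)(C)[C@@H]1O[C@H](CCO)C(=O)O1 | intermediate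
4 | (2R,5R)-2-tert-butyl-5-[2-(tert-butyldiphenylsilyloxy)ethyl]-1,3-dioxolan-4-one | CC(C)(C)[C@@H]1O[C@H](CCO[Si](c2ccccc2)(c2ccccc2)C(C)(C)C)C(=O)O1 | intermediate
5 | (E)-crotonaldehyde | C/C=C/C=O | starting material
6 | lithium enolate of 4 (formed in situ) | CC(C)(C)[C@@H]1OC(CCO[Si](c2ccccc2)(c2ccccc2)C(C)(C)C)=C(O[Li])O1 | intermediate
7 | (2R,5S)-2-tert-butyl-5-[2-(tert-butyldiphenylsilyloxy)ethyl]-5-[(1S,2E)-1-hydroxybut-2-enyl]-1,3-dioxolan-4-one | CC(C)(C)[C@@H]1O[C@@](CCO[Si](c2ccccc2)(c2ccccc2)C(C)(C)C)([C@@H](O)/C=C/C)C(=O)O1 | intermediate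
8 | (2S,3S,4E)-2-[2-(tert-butyldiphenylsilyloxy)ethyl]-2,3-dihydroxy-N-methoxy-N-methylhex-4-enamide | CON(C)C(=O)[C@](O)(CCO[Si](c1ccccc1)(c1ccccc1)C(C)(C)C)[C@@H](O)/C=C/C | intermediate
9 | (4S,5S)-4-[2-(tert-butyldiphenylsilyloxy)ethyl]-N-methoxy-N,2,2-trimethyl-5-[(E)-prop-1-enyl]-1,3-dioxolane-4-carboxamide | CON(C)C(=O)[C@@]1(CCO[Si](c2ccccc2)(c2ccccc2)C(C)(C)C)OC(C)(C)O[C@H]1/C=C/C | intermediate
10 | (4S,5S)-4-[2-(tert-butyldiphenylsilyloxy)ethyl]-N-methoxy-N,2,2-trimethyl-5-[(2R,3S)-3-methyloxiran-2-yl]-1,3-dioxolane-4-carboxamide | CON(C)C(=O)[C@@]1(CCO[Si](c2ccccc2)(c2ccccc2)C(C)(C)C)OC(C)(C)O[C@H]1[C@@H]3O[C@H]3C | intermediate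
11 | 5-chloropent-1-yne | C#CCCCCl | starting material
12 | (E)-(5-chloro-2-methylpent-1-enyl)dimethylalane (formed in situ) | C[Al](C)/C=C(\C)CCCCl | intermediate
13 | (E)-5-chloro-1-iodo-2-methylpent-1-ene | I/C=C(\C)CCCCl | intermediate
14 | (E)-(5-chloro-2-methylpent-1-enyl)lithium (formed in situ) | [Li]/C=C(\C)CCCCl | intermediate
15 | enone: (E)-6-chloro-3-methylhex-2-en-1-one bearing at C1 the (4S,5S)-dioxolan-4-yl unit of 10 | ClCCC/C(C)=C/C(=O)[C@@]1(CCO[Si](c2ccccc2)(c2ccccc2)C(C)(C)C)OC(C)(C)O[C@H]1[C@@H]3O[C@H]3C | intermediate
16 | (6S)-allylic alcohol from 15 (6S,7R,8S,9R,10S; 4E) | ClCCC/C(C)=C/[C@H](O)[C@@]1(CCO[Si](c2ccccc2)(c2ccccc2)C(C)(C)C)OC(C)(C)O[C@H]1[C@@H]3O[C@H]3C | intermediate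
17 | O6 tert-butyldimethylsilyl ether of 16 | ClCCC/C(C)=C/[C@H](O[Si](C)(C)C(C)(C)C)[C@@]1(CCO[Si](c2ccccc2)(c2ccccc2)C(C)(C)C)OC(C)(C)O[C@H]1[C@@H]3O[C@H]3C | intermediate
18 | 9-hydroxy-10-acetylthio chloride (6S,7S,8S,9S,10R) | ClCCC/C(C)=C/[C@H](O[Si](C)(C)C(C)(C)C)[C@@]1(CCO[Si](c2ccccc2)(c2ccccc2)C(C)(C)C)OC(C)(C)O[C@H]1[C@H](O)[C@@H](C)SC(C)=O | intermediate
19 | 9-hydroxy-10-thiol chloride (formed in situ) | ClCCC/C(C)=C/[C@H](O[Si](C)(C)C(C)(C)C)[C@@]1(CCO[Si](c2ccccc2)(c2ccccc2)C(C)(C)C)OC(C)(C)O[C@H]1[C@H](O)[C@@H](C)S | intermediate
20 | eleven-membered cyclic sulfide, 9-OH (6S,7S,8S,9S,10R; 4E) | CC(C)(C)[Si](C)(C)O[C@H]1/C=C(\C)CCCS[C@H](C)[C@@H](O)[C@@H]3OC(C)(C)O[C@]13CCO[Si](c2ccccc2)(c2ccccc2)C(C)(C)C | intermediate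
21 | eleven-membered cyclic sulfide, 9-OPMB | CC(C)(C)[Si](C)(C)O[C@H]1/C=C(\C)CCCS[C@H](C)[C@@H](OCc2ccc(OC)cc2)[C@@H]3OC(C)(C)O[C@]13CCO[Si](c4ccccc4)(c4ccccc4)C(C)(C)C | intermediate
22 | cyclic sulfoxide (formed in situ; configuration at sulfur undefined) | CC(C)(C)[Si](C)(C)O[C@H]1/C=C(\C)CCCS(=O)[C@H](C)[C@@H](OCc2ccc(OC)cc2)[C@@H]3OC(C)(C)O[C@]13CCO[Si](c4ccccc4)(c4ccccc4)C(C)(C)C | intermediate
23 | eleven-membered cyclic sulfone (6S,7S,8S,9S,10R; 4E) | CC(C)(C)[Si](C)(C)O[C@H]1/C=C(\C)CCCS(=O)(=O)[C@H](C)[C@@H](OCc2ccc(OC)cc2)[C@@H]3OC(C)(C)O[C@]13CCO[Si](c4ccccc4)(c4ccccc4)C(C)(C)C | intermediate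
24 | C1-bromo sulfone (formed in situ; C1 configuration undefined) | CC(C)(C)[Si](C)(C)O[C@H]1/C=C(\C)CCC(Br)S(=O)(=O)[C@H](C)[C@@H](OCc2ccc(OC)cc2)[C@@H]3OC(C)(C)O[C@]13CCO[Si](c4ccccc4)(c4ccccc4)C(C)(C)C | intermediate
25 | bicyclic episulfone (formed in situ; cis-fused at C1/C10, face undefined) | CC(C)(C)[Si](C)(C)O[C@H]1/C=C(\C)CCC5S(=O)(=O)C5(C)[C@@H](OCc2ccc(OC)cc2)[C@@H]3OC(C)(C)O[C@]13CCO[Si](c4ccccc4)(c4ccccc4)C(C)(C)C | intermediate
26 | ten-membered (4E,1(10)Z)-diene (6S,7S,8S,9R) | CC(C)(C)[Si](C)(C)O[C@H]1/C=C(\C)CC/C=C(/C)[C@@H](OCc2ccc(OC)cc2)[C@@H]3OC(C)(C)O[C@]13CCO[Si](c4ccccc4)(c4ccccc4)C(C)(C)C | intermediate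
27 | C6,C12-diol (6S,7R,8S,9R) | O[C@H]1/C=C(\C)CC/C=C(/C)[C@@H](OCc2ccc(OC)cc2)[C@@H]3OC(C)(C)O[C@]13CCO | intermediate
28 | C12 lactol (formed in situ; C12 configuration undefined) | OC1O[C@H]2/C=C(\C)CC/C=C(/C)[C@@H](OCc3ccc(OC)cc3)[C@@H]4OC(C)(C)O[C@]24C1 | intermediate
29 | cis-fused 6,12-lactone acetonide (6S,7R,8S,9R) | O=C1O[C@H]2/C=C(\C)CC/C=C(/C)[C@@H](OCc3ccc(OC)cc3)[C@@H]4OC(C)(C)O[C@]24C1 | intermediate
30 | 7,8-dihydroxy-6,12-lactone, 9-OPMB (6S,7S,8S,9R) | O=C1O[C@H]2/C=C(\C)CC/C=C(/C)[C@@H](OCc3ccc(OC)cc3)[C@H](O)[C@@]2(O)C1 | intermediate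
31 | C11 dimethylaminomethyl lactone (formed in situ; C11 configuration undefined) | CN(C)CC1C(=O)O[C@H]2/C=C(\C)CC/C=C(/C)[C@@H](OCc3ccc(OC)cc3)[C@H](O)[C@@]12O | intermediate
32 | C11 trimethylammoniomethyl lactone iodide (formed in situ) | C[N+](C)(C)CC1C(=O)O[C@H]2/C=C(\C)CC/C=C(/C)[C@@H](OCc3ccc(OC)cc3)[C@H](O)[C@@]12O.[I-] | intermediate
33 | α-methylene lactone 7,8-diol, 9-OPMB (6S,7S,8S,9R) | C=C1C(=O)O[C@H]2/C=C(\C)CC/C=C(/C)[C@@H](OCc3ccc(OC)cc3)[C@H](O)[C@@]12O | intermediate
34 | angelic acid | C/C=C(/C)C(O)=O | starting material
35 | angelic 2,4,6-trichlorobenzoic anhydride (formed in situ) | C/C=C(/C)C(=O)OC(=O)c1c(Cl)cc(Cl)cc1Cl | intermediate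
36 | C8 angelate, 9-OPMB (6S,7R,8S,9R) | C=C1C(=O)O[C@H]2/C=C(\C)CC/C=C(/C)[C@@H](OCc3ccc(OC)cc3)[C@H](OC(=O)/C(C)=C\C)[C@@]12O | intermediate
37 | CNP0292337.1 (6S,7R,8S,9R; 4E,1(10)Z) | C=C1C(=O)O[C@H]2/C=C(\C)CC/C=C(/C)[C@@H](O)[C@H](OC(=O)/C(C)=C\C)[C@@]12O | target

## Step count and least certain steps

Total: 22 steps. Longest linear sequence: 21 steps (1 → 37 through steps 1–7 and 9–22); step 8 is the only side branch.

Step 16 (key step). The likeliest failures are E1cB loss of the C9 ether from the C10 carbanion (vinyl sulfone), double bromination at C1, and erosion of Z selectivity if the episulfone is epimerised before it loses SO2. The fallback is a stepwise Ramberg–Bäcklund sequence from 23. Kinetic deprotonation at the C1 methylene with LiN(SiMe3)2 in THF at −78 °C and a quench with C2Cl6 gives the isolated C1-chloro sulfone F1, with one halogen at a defined carbon. KOtBu in THF from −78 to 0 °C then effects the contraction and returns to 26. The C10 carbanion is then generated only at low temperature and only in the presence of the leaving group.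

Step 4. The likeliest failure is poor facial selectivity at the aldehyde carbon (C8), with retro-aldol on warming as a second risk. The fallback sets C8 by reduction and starts from 4. Aldol addition of 6 to but-2-ynal gives the propargylic alcohol epimers F2. Dess–Martin oxidation gives the ynone F3. Noyori transfer hydrogenation with RuCl[(R,R)-TsNCH(Ph)CH(Ph)NH2](p-cymene) in iPrOH is expected, by analogy with simple ynones, to give the (8S)-propargylic alcohol F4. Hydroxyl-directed trans-hydrogenation with Cp*RuCl(cod) under H2 then returns to 7.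

Step 10. The likeliest failure is erosion of Felkin selectivity, because the two carbon arms on C7 may not differ enough in size; the hindered Weinreb amide may also lose its methoxy group in step 9. The fallback forms C5–C6 and the C6 stereocentre in one chelation-controlled addition and starts from 10. Reduction with iBu2AlH at −78 °C gives the aldehyde F5. Alkenyllithium 14 is transmetalated with MgBr2·OEt2 to the alkenylmagnesium bromide F6, which is added in CH2Cl2/Et2O at −78 °C. Attack on the convex face of the O6/O7 magnesium chelate, the side of the CH2CH2OSi arm, should give the same 6S alcohol and return to 16.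

Step 12. The likeliest failures are slow opening of the hindered epoxide, acid-promoted participation of a neighbouring ether oxygen, and some attack at C9. The fallback reverses the order of the two C–S bond formations and starts from 17. KSAc in DMF displaces the primary chloride to give the C1 thioacetate F7 with the epoxide intact. K2CO3 in degassed MeOH at high dilution then frees the C1 thiolate, which opens the epoxide at C10 intramolecularly and returns to 20.

Step 20. The likeliest failures are translactonisation by the C8 alkoxide to the 8,12-olide, poor solubility of the trianion, and methylene-acetal formation across O7/O8 during N-methylation. The fallback masks O8 first and starts from 30. Et3SiCl and imidazole silylate the secondary hydroxyl selectively to give the 8-O-triethylsilyl lactone F8. The dianion (LiN(SiMe3)2, 2.2 equiv), Eschenmoser's salt, MeI and NaHCO3 give the 8-O-triethylsilyl methylene lactone F9. HF·pyridine then returns to 33.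

## Further compounds

F1 | step 16 | C1-chloro cyclic sulfone | CC(C)(C)[Si](C)(C)O[C@H]1/C=C(\C)CCC(Cl)S(=O)(=O)[C@H](C)[C@@H](OCc2ccc(OC)cc2)[C@@H]3OC(C)(C)O[C@]13CCO[Si](c4ccccc4)(c4ccccc4)C(C)(C)C
F2 | step 4 | but-2-ynal aldol adduct (C8 epimers) | CC(C)(C)[C@@H]1O[C@@](CCO[Si](c2ccccc2)(c2ccccc2)C(C)(C)C)(C(O)C#CC)C(=O)O1
F3 | step 4 | C8 ynone | CC(C)(C)[C@@H]1O[C@@](CCO[Si](c2ccccc2)(c2ccccc2)C(C)(C)C)(C(=O)C#CC)C(=O)O1
F4 | step 4 | (8S)-propargylic alcohol | CC(C)(C)[C@@H]1O[C@@](CCO[Si](c2ccccc2)(c2ccccc2)C(C)(C)C)([C@@H](O)C#CC)C(=O)O1
F5 | step 10 | C6 aldehyde | O=C[C@@]1(CCO[Si](c2ccccc2)(c2ccccc2)C(C)(C)C)OC(C)(C)O[C@H]1[C@@H]3O[C@H]3C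
F6 | step 10 | (E)-(5-chloro-2-methylpent-1-enyl)magnesium bromide | Br[Mg]/C=C(\C)CCCCl
F7 | step 12 | C1 thioacetate epoxide | CC(=O)SCCC/C(C)=C/[C@H](O[Si](C)(C)C(C)(C)C)[C@@]1(CCO[Si](c2ccccc2)(c2ccccc2)C(C)(C)C)OC(C)(C)O[C@H]1[C@@H]3O[C@H]3C
F8 | step 20 | 8-O-triethylsilyl lactone | O=C1O[C@H]2/C=C(\C)CC/C=C(/C)[C@@H](OCc3ccc(OC)cc3)[C@H](O[Si](CC)(CC)CC)[C@@]2(O)C1
F9 | step 20 | 8-O-triethylsilyl methylene lactone | C=C1C(=O)O[C@H]2/C=C(\C)CC/C=C(/C)[C@@H](OCc3ccc(OC)cc3)[C@H](O[Si](CC)(CC)CC)[C@@]12O
A1 | alternative 1 | ten-membered 6,7-diol with C7 ethynyl, C8 angelate and C9 triethylsilyl ether | C#C[C@@]1(O)[C@@H](O)/C=C(\C)CC/C=C(/C)[C@@H](O[Si](CC)(CC)CC)[C@@H]1OC(=O)/C(C)=C\C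
A2 | alternative 1 | C9 triethylsilyl ether of the target | C=C1C(=O)O[C@H]2/C=C(\C)CC/C=C(/C)[C@@H](O[Si](CC)(CC)CC)[C@H](OC(=O)/C(C)=C\C)[C@@]12O
A3 | alternative 2 | open-chain C8 aldehyde with 3-(bromomethyl)-4-(4-methoxybenzyloxy)butenolide at C6 | O=C[C@H](O[Si](C)(C)C(C)(C)C)/C(C)=C\CC/C(C)=C/[C@@H]1OC(=O)C(CBr)=C1OCc2ccc(OC)cc2
A4 | alternative 2 | bicyclic methylene lactone with free C8 hydroxyl | C=C1C(=O)O[C@H]2/C=C(\C)CC/C=C(/C)[C@@H](O[Si](C)(C)C(C)(C)C)[C@H](O)[C@@]12OCc3ccc(OC)cc3
A5 | alternative 3 | trans-decalin C9 alcohol with equatorial C5 mesylate | C[C@@]12CCC=C(C)[C@@]1(O)[C@@H]3OC(C)(C)O[C@]3(C(=C)CO[Si](C)(C)C(C)(C)C)[C@@H](OCOCC[Si](C)(C)C)[C@H]2OS(C)(=O)=O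
A6 | alternative 3 | ten-membered (4E,1(10)Z)-dienone with C9 ketone | C[Si](C)(C)CCOCO[C@H]1/C=C(\C)CC/C=C(/C)C(=O)[C@@H]2OC(C)(C)O[C@]12C(=C)CO[Si](C)(C)C(C)(C)C
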